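The numbers in the tables are simulated with made-up constants; noise was put on by code.

If the red flask has lost its Q and J has stopped rising while X and E remain, waiting is no remedy for it, and the question becomes where its end lies.

common to all: Q 0.80 M; G 0.33 mol%

| flask | E | temperature | remark | time |
|---|---|---|---|---|
| red | 1 equiv | 90 °C | the very flask that is asked about, followed so far |  |
| violet | 1 equiv | 75 °C | run made earlier |  |
| flask | 1.00 equiv | 90 °C |  | 2.0 d |

| run | time / h | J / % | Q / % |
|---|---|---|---|
| red | 5.00 | 36.1 | 8.4 |
| red | 15.0 | 62.6 | 1.7 |
| red | 25.0 | 66.2 | 0 |
| red | 40.0 | 66.4 | 1.3 |
| violet | 10.0 | 35.1 | 17.1 |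
| violet | 30.0 | 65.6 | 1.6 |
| violet | 48.0 | 69.8 | 0 |
| violet | 96.0 | 71.6 | 0.4 |

(readings scatter by 1 percentage point)

- J taken out counts as made
- the analysis behind the earlier runs scatters by 1 percentage point, standard deviation
- on the list of suspects stand: Q + G -> G + X; E + G + X <-> G + J
- additions bring no volume worth counting

- west: at 2.0 d add E, 100% of the amount charged, then wait 50 h
- north-east: at 2.0 d add G, 50.0% of the amount charged, then wait 50 h
- south: at 2.0 d raise the temperature by 20 K, then wait 50 h
- north-west: at 2.0 d take out 90% of the J then present, then wait 50 h
- north: change nothing and wait 50 h more

- J, in percent of the Q first charged, at 2.0 d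
- the remedy with the largest gain of J, or "none" below 2 percentage points (west / north-east / south / north-west / north / none)
- J present, with what was taken out counted in, in percent of the Q first charged, after south
- J present, with what was taken out counted in, in percent of the Q first charged, after north

On the list of suspects, Q turns into X on G, and E joins X on G, reversibly, to give J. In the red run at 90 °C, Q reads 0% at 25.0 h, and J then moves by 0.2 percentage points up to 40.0 h, less than the scatter of 1 point. The violet run, with the same charges at 75 °C, reads J at 71.6% at 96.0 h, more than the 66.4% of red. X and E are not among the readings, but with equal charges of Q and E and with Q counted at the 0% it read, the balance leaves about 33.6% of the charge for each in the red run, so I do not read its halt as a shortage of material.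

The red reading gives 5.88 for the plateau quotient, [J]/([X][E]) with each concentration taken as a fraction of the charge of Q. The violet reading gives 8.88. The charges of red and violet are equal and their temperatures differ, and the quotient read from the colder violet run is larger than the one read from red, so I read both runs as thermodynamic control.

So I put the red flask at 66.4% at 2.0 d, and I expect north and north-east to leave it there. With the quotient held, adding 100% of the E charged gives 86.9%. I expect south to lose J, since the colder violet run reads higher in J than red.

The forecast gives 66.4% (from 65.5% to 67.3%), 66.4% after north and 59.5% after south (from 56.5% to 62.5%), and it names west. Its ground is this: “I read these plateaus as the equilibrium of E + X ⇌ J, which is exothermic”.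

The red flask gives 67.0% at 2.0 d, 67.0% after north and 61.7% after south, and left ten times as long it stands at 67.0%.

    Q + G → G + X (k = 188 M⁻¹ h⁻¹, Ea = 70.0 kJ mol⁻¹)
    E + G + X ⇌ G + J (K = 7.70 M⁻¹, k = 104 M⁻² h⁻¹, Ea = 42.0 kJ mol⁻¹, ΔH = −22.0 kJ mol⁻¹)
    (constants at 90 °C)

The quotient held at 5.88 puts west 20 points above the red flask, and the gain the flask gives for west is 20 points, more than the 14 points of north-west. On a second flask, the same recipe charged with 0.600 equiv of E, the same quotient gives 45.7%, and that flask holds J at 46.1%.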